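## Analysis of the target

Target 35 is a 1,2-dioxolane (ring atoms O1, O2, C3, C4, C5) in which both ring carbons next to oxygen are fully substituted. C3 carries a methyl group and the CH2CO2H arm. C5 carries a methyl group and a fifteen-carbon chain (C1′ to C15′) with a 7′E,9′E-diene and a skipped 12′Z-alkene. C3 is R and C5 is S, which puts the two methyl groups trans on the ring. The two centres are separated by the C4 methylene, so neither can direct the other through an adjacent bond, and neither has a hydrogen through which it could be corrected later.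

The O–O bond does not tolerate metal hydrides at ambient temperature, low-valent metals, hydrogenation catalysts or hard carbanions. The carbonyl group of the acid is β to O2, so an enolate there would expel the peroxide. C11′ is doubly allylic and the triene can slip into conjugation under base.

The difficulty is to set two quaternary C–O stereocentres in a 1,3-relationship and then to build a base-sensitive triene with the peroxide already in place.

The strategy rests on C3. Its four substituents (methyl, O2, the CH2CO2H arm, C4) are arranged as methyl, hydroxyl, CH2C(=O)O and CH2CH2O are at the carbinol carbon of (R)-mevalonolactone 1. The O2–C3 bond can therefore be bought, provided the ring is closed at O1–O2 and not at a C–O bond.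

## Retrosynthetic reasoning

**35 to 33.** The carboxyl group is taken back to the primary alcohol 34 and its silyl ether 33. No skeletal bond is cut. A carbonyl group β to O2 would not survive the basic olefinations that build the chain, whereas a silyl ether does. The forward step is a late, neutral, metal-free oxidation.

**33 to 29 and 32.** The C9′=C10′ bond is cut. This leaves the skipped Z-alkene in the six-carbon sulfone 32, made via 31 from 30, in which the Z geometry is bought. The peroxide fragment then carries an E-enal, 29, which cannot lose its conjugation. The forward reaction must give an E-alkene from an enal and an alkyl sulfone. Enal 29 goes back to aldehyde 28 by a two-carbon formyl olefination that sets the 7′E geometry.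

**28 to 22 and 25.** The C2′–C3′ bond is cut because the C5 arm is born only two carbons long. A Wittig reaction followed by a metal-free hydrogen transfer is the only C–C coupling here that keeps organometallic reagents and hydrogenation catalysts away from the peroxide. Ylide 25 (from salt 24, from bromide 23) carries C7′ as an acetal, so that 26 is reduced to 27 and 27 unmasks to 28 in one deprotection.

**22 to 20.** Aldehyde 22 comes from alcohol 21 and this from 20. The two arms of 20 bear silyl ethers of different acid stability, so the C5 arm can be opened first while the C3 arm stays masked.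

**20 to 18 (key disconnection).** The O1–O2 bond is cut. Every other ring bond to oxygen is a C–O bond at a quaternary stereocentre, and closing one of those would require clean substitution at a tertiary carbon. Cutting O–O moves all stereochemistry into acyclic chemistry: 18 already contains both C–O bonds with their final configuration. The forward step has to make the terminal oxygen of the hydroperoxide a leaving group (19) and let the C3 alkoxide attack the inner oxygen.

**18 to 14.** The C5–OOH bond is cut. Perhydrolysis of oxetane 14 at its tertiary carbon gives 15; exchange of the C3 protecting group (16) and silylation of the liberated primary hydroxyl (via 17) give 18. An oxetane is chosen because ring strain lets the tertiary C–O bond break under conditions mild enough for substitution with inversion. The same event also releases the two-carbon C5 arm as an alcohol.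

**14 to 10.** Oxetane 14 is the cyclic ether of 1,3-diol 12 (through monotosylate 13). Diol 12 is the hydride-opening product of epoxy alcohol 11, and 11 comes from E-allylic alcohol 10 by Sharpless epoxidation. The epoxidation sets the C5–O bond with the configuration opposite to that of the target, because the perhydrolysis inverts it.

**10 to 7.** The C5–CH3 and C6–C7 bonds are cut. Carboalumination of terminal alkyne 8 (through alkenylalane 9) gives the trisubstituted E-alkene with full control of geometry. Alkyne 8 is the one-carbon homologue of aldehyde 7.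

**7 to 1.** No skeletal bond is cut; the two ends of the mevalonate chain only exchange oxidation level. The lactone carbonyl carbon of 1 (the future carboxyl carbon of 35) is reduced and protected (3, 4, 5, 6). The CH2O end is oxidised to aldehyde 7 and becomes C5. Using the lactone carbonyl as C5 would be shorter, but it would give the enantiomer at C3. Lactone 1 is opened through salt 2 before any reduction, because full reduction of the lactone would make the two arms identical and erase the stereocentre.

## Alternatives that were turned down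

**Alternative 1: two-fold alkylation of a bis-peroxyketal.**
- Disconnection: both exocyclic C–CH2 bonds at C3 and C5 are cut on an intact ring, which leads to 3,5-dimethoxy-3,5-dimethyl-1,2-dioxolane A2.
- Forward key step: a strong Lewis acid ionises the two peroxyketal carbons of A2 one after the other, and a silyl ketene acetal traps each cyclic peroxycarbenium ion to give diester A1.
- For: the ring comes in very few steps from commodity chemicals; both arms arrive at the acid oxidation level; capture of dioxolanyl cations by silyl ketene acetals is an established reaction type.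
- Against: A1 is racemic, so half the material is lost on resolution. The trans/cis outcome of the second alkylation is set only by a small difference between a methyl and an acetate arm. The two ester arms of A1 are identical, so one must be singled out statistically and then reduced and homologated next to the peroxide. Peroxycarbenium ions can also fragment.
- Comparison: alternative 1 is clearly shorter. The chosen route offers absolute configuration at both centres by design and arms that are different from the first step.

**Alternative 2: double perhydrolysis of a C2-symmetric bis-oxetane.**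
- Disconnection: O2–C3 and O1–C5 are cut, which leads to bis-oxetane A4.
- Forward key step: Lewis-acid perhydrolysis opens one oxetane of A4 at its tertiary carbon, and the new hydroperoxide opens the second oxetane 5-exo to give diol A3.
- For: it is the shortest stereocontrolled entry to the ring; symmetry halves the work; both bond formations are of known type, so its ring closure has closer precedent than the one chosen here.
- Against: both quaternary centres must invert cleanly at a tertiary carbon. Any ionisation at either gives the cis (meso) dioxolane. The first adduct can take up a second peroxide or oligomerise. The two hydroxyethyl arms of A3 are equivalent and must be told apart statistically.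
- Comparison: alternative 2 is stronger on step count and precedent. The chosen route makes only C5 depend on an invertive opening, takes C3 untouched from the chiral pool, has different arms from the start, and confines the unproven event to a bond that touches no stereocentre.

**Alternative 3: iodonium-induced peroxycyclisation.**
- Disconnection: O1–C5 is cut, which leads to unsaturated hydroperoxide A6.
- Forward key step: an electrophilic iodine reagent activates the trisubstituted alkene of A6, and the C3 hydroperoxide attacks the methyl-bearing carbon 5-exo, anti to iodine, to give iodide A5.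
- For: halonium-driven cyclisation of unsaturated hydroperoxides is known; the regiochemistry is Markovnikov and exo; seven chain carbons are already in place, which would save the Wittig, reduction and acetal steps of the chosen route.
- Against: the new quaternary centre C5 is set by 1,3-induction from a C3 whose methyl and hydroxyethyl groups differ little, so facial selectivity should be low. The iodine on C1′ must then be removed reductively, and a radical at C1′ is β to the O–O bond and would collapse to an epoxide and an alkoxy radical. A6 also needs its own stereodefined trisubstituted alkene.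
- Comparison: alternative 3 is stronger on precedent for the closure and on chain economy. The chosen route fixes both centres before the ring is closed and has no halogen to remove.

Key step: step 14

Assumption: (R)-mevalonolactone 1, 2-(4-bromobutyl)-1,3-dioxolane 23 and (3Z)-hex-3-en-1-ol 30 are taken as purchasable; every other numbered compound is made.

## Route

Step 1
Reactants: 1 (R)-mevalonolactone
Product: 3 methyl (3R)-3,5-dihydroxy-3-methylpentanoate, via potassium mevalonate 2 (not isolated)
Conditions: KOH (1.0 equiv), MeOH/H2O, rt; evaporate; MeI, DMF, 0 °C to rt; used crude at once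
Reagents that add atoms: potassium hydroxide, [K+].[OH-]; iodomethane, CI
Why: Saponification of the δ-lactone and SN2 O-methylation of the carboxylate give the open hydroxy ester without touching the C3–O bond; immediate silylation in step 2 forestalls relactonisation.

Step 2
Reactants: 3 methyl (3R)-mevalonate
Product: 4 methyl (3R)-3-methyl-3,5-bis(triethylsilyloxy)pentanoate
Conditions: Et3SiOTf (2.4 equiv), 2,6-lutidine, CH2Cl2, −78 to 0 °C
Reagents that add atoms: triethylsilyl trifluoromethanesulfonate, CC[Si](CC)(CC)OS(=O)(=O)C(F)(F)F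
Why: A silyl triflate caps both the primary and the hindered tertiary hydroxyl. The tertiary ether later prevents retro-aldol cleavage and six-membered ether formation; the primary one marks the end that becomes C5.

Step 3
Reactants: 4 bis-silylated methyl ester
Product: 5 (3S)-3-methyl-3,5-bis(triethylsilyloxy)pentan-1-ol
Conditions: i-Bu2AlH (2.5 equiv), CH2Cl2, −78 to 0 °C
Reagents that add atoms: none
Why: Ester-to-alcohol reduction by an aluminium hydride. The two arms stay different because one is a free alcohol and the other a silyl ether; the change of descriptor is a priority effect only.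

Step 4
Reactants: 5 primary alcohol
Product: 6 tert-butyl{[(3R)-3-methyl-3,5-bis(triethylsilyloxy)pentyl]oxy}diphenylsilane
Conditions: TBDPSCl, imidazole, DMF, 0 °C to rt
Reagents that add atoms: tert-butyl(chloro)diphenylsilane, CC(C)(C)[Si](Cl)(c1ccccc1)c1ccccc1
Why: Imidazole-promoted silylation of the only free hydroxyl; this robust ether masks the future carboxyl carbon until step 25.

Step 5
Reactants: 6 tris-silyl ether
Product: 7 (3S)-5-(tert-butyldiphenylsilyloxy)-3-methyl-3-(triethylsilyloxy)pentanal
Conditions: (COCl)2, DMSO, CH2Cl2, −78 to −40 °C; Et3N, −78 °C to rt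
Reagents that add atoms: none
Why: Under Swern conditions a primary triethylsilyl ether is cleaved by the chlorosulfonium species and oxidised in the same flask. The tertiary triethylsilyl and the tert-butyldiphenylsilyl ethers are too hindered to react (oxidative desilylation, Swern oxidation).

Step 6
Reactants: 7 aldehyde
Product: 8 tert-butyl{[(3R)-3-methyl-3-(triethylsilyloxy)hex-5-yn-1-yl]oxy}diphenylsilane
Conditions: dimethyl (1-diazo-2-oxopropyl)phosphonate, K2CO3, MeOH, 0 °C to rt
Reagents that add atoms: dimethyl (1-diazo-2-oxopropyl)phosphonate, CC(=O)C(=[N+]=[N-])P(=O)(OC)OC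
Why: Seyferth–Gilbert homologation in its Ohira–Bestmann form turns the aldehyde into a terminal alkyne under mild carbonate conditions. The aldehyde carbon becomes the internal alkyne carbon, the future C5.

Step 7
Reactants: 8 terminal alkyne
Product: 10 (2E,5R)-7-(tert-butyldiphenylsilyloxy)-3,5-dimethyl-5-(triethylsilyloxy)hept-2-en-1-ol, via alkenylalane 9 (not isolated)
Conditions: Me3Al (2.5 equiv), Cp2ZrCl2 (0.25 equiv), CH2Cl2, 0 °C to rt; then n-BuLi, THF, −78 °C; (CH2O)n, −78 °C to rt
Reagents that add atoms: trimethylaluminium, C[Al](C)C; formaldehyde (as paraformaldehyde), C=O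
Why: Zirconium-catalysed Negishi carboalumination adds methyl and aluminium syn across the alkyne, with methyl on the internal carbon. The alkenylalane, as its butyl ate complex, is hydroxymethylated with retention, which fixes the E-trisubstituted allylic alcohol.

Step 8
Reactants: 10 E-allylic alcohol
Product: 11 [(2S,3S)-3-{(2S)-4-(tert-butyldiphenylsilyloxy)-2-methyl-2-(triethylsilyloxy)butyl}-3-methyloxiran-2-yl]methanol
Conditions: Ti(OiPr)4 (10 mol%), L-(+)-diisopropyl tartrate (12 mol%), t-BuOOH, 4 Å molecular sieves, CH2Cl2, −20 °C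
Reagents that add atoms: tert-butyl hydroperoxide, CC(C)(C)OO
Why: Sharpless asymmetric epoxidation. With L-(+)-tartrate an E-3,3-disubstituted allylic alcohol gives the (2S,3S)-epoxide, the sense established for geraniol-type substrates, so the C5–O bond is set by the reagent and the remote C3 centre has little influence.

Step 9
Reactants: 11 epoxy alcohol
Product: 12 (3R,5S)-7-(tert-butyldiphenylsilyloxy)-3,5-dimethyl-5-(triethylsilyloxy)heptane-1,3-diol
Conditions: NaAlH2(OCH2CH2OMe)2, THF, 0 °C
Reagents that add atoms: none
Why: The aluminate formed at the primary hydroxyl delivers hydride to the neighbouring epoxide carbon, so 2,3-epoxy alcohols open to 1,3-diols. The C5–O bond is not touched and keeps its configuration.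

Step 10
Reactants: 12 1,3-diol
Product: 14 tert-butyl{(3S)-3-methyl-4-[(2R)-2-methyloxetan-2-yl]-3-(triethylsilyloxy)butoxy}diphenylsilane, via monotosylate 13 (not isolated)
Conditions: KOt-Bu (1.05 equiv), TsCl (1.0 equiv), THF, 0 °C; then KOt-Bu (1.2 equiv), 0 °C to rt
Reagents that add atoms: none
Why: Selective sulfonylation of the primary alkoxide is followed by 4-exo-tet Williamson closure from the tertiary alkoxide, helped by the gem-disubstitution at C5. The silyl ether at C3 blocks the otherwise faster six-membered ether formation, and C5 is retained because displacement occurs at the primary carbon.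

Step 11
Reactants: 14 oxetane
Product: 15 (3S,5S)-7-(tert-butyldiphenylsilyloxy)-3-hydroperoxy-3,5-dimethyl-5-(triethylsilyloxy)heptan-1-ol
Conditions: anhydrous H2O2 in Et2O (10 equiv), Me3SiOTf (0.3 equiv), Et2O, −78 to −20 °C
Reagents that add atoms: hydrogen peroxide, OO
Why: Lewis-acid activation of the oxetane oxygen and attack of hydrogen peroxide at the more substituted carbon is a known route to 3-hydroperoxy alkanols. The peroxide enters on the ion-paired oxonium from the side opposite to the departing oxygen, so C5 is inverted to the configuration needed in the ring.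

Step 12
Reactants: 15 silylated hydroperoxy alcohol
Product: 16 (3S,5S)-7-(tert-butyldiphenylsilyloxy)-3-hydroperoxy-3,5-dimethylheptane-1,5-diol
Conditions: camphorsulfonic acid (10 mol%), MeOH/CH2Cl2, 0 °C to rt
Reagents that add atoms: none
Why: Mild acid-catalysed methanolysis removes the tertiary triethylsilyl ether; the far more acid-stable tert-butyldiphenylsilyl ether and the tertiary hydroperoxide are unaffected.

Step 13
Reactants: 16 hydroperoxy diol
Product: 18 (3S,5S)-7-(tert-butyldimethylsilyloxy)-1-(tert-butyldiphenylsilyloxy)-5-hydroperoxy-3,5-dimethylheptan-3-ol, via bis-silyl peroxide 17 (not isolated)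
Conditions: TBSCl (2.5 equiv), imidazole, DMF, 0 °C; then K2CO3 (cat.), MeOH, 0 °C
Reagents that add atoms: tert-butyl(chloro)dimethylsilane, CC(C)(C)[Si](C)(C)Cl
Why: The primary alcohol and the hydroperoxide are both silylated, while the tertiary alcohol is too hindered for the silyl chloride. Brief carbonate methanolysis then cleaves only the silyl peroxide, because a peroxide anion leaves silicon far more readily than an alkoxide.

Step 14
Reactants: 18 1,3-hydroxy hydroperoxide
Product: 20 tert-butyl(2-{(3S,5S)-5-[2-(tert-butyldiphenylsilyloxy)ethyl]-3,5-dimethyl-1,2-dioxolan-3-yl}ethoxy)dimethylsilane, via peroxysulfonate 19 (not isolated)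
Conditions: KN(SiMe3)2 (1.0 equiv), THF, −78 °C; 2,4,6-(i-Pr)3C6H2SO2Cl (1.05 equiv), −78 °C; then KN(SiMe3)2 (1.1 equiv), −78 to −40 °C
Reagents that add atoms: none
Why: Proposed new method: the first equivalent of KN(SiMe3)2 removes only the hydroperoxide proton, which is several pKa units more acidic than the tertiary carbinol, and the peroxy anion is sulfonylated at its terminal oxygen to give 19, in which arenesulfonate is a leaving group on oxygen. The second equivalent generates the C3 alkoxide, which attacks the C5-bound peroxide oxygen along the O–O axis and expels sulfonate, so that O1–O2 is formed by SN2 at oxygen. The closest known reaction types are dioxirane formation by intramolecular alkoxide attack on a peroxysulfate oxygen, ether formation by carbanion attack on the alkyl-bearing oxygen of peresters and dialkyl peroxides, and the Criegee rearrangement of tertiary peroxysulfonates, which is the competing channel. The ring closes 5-exo-tet at oxygen, the sulfonate leaving from outside the forming 1,2-dioxolane. No stereocentre is created: neither C3–O nor C5–O is made or broken, so both quaternary centres enter the ring with retention and the methyl groups end up trans. The step therefore needs chemoselectivity only, namely attack at oxygen ahead of 1,2-alkyl shift from C5 to oxygen, of sulfonyl transfer to the alkoxide and of fragmentation. The 2,4,6-triisopropylphenyl group shields sulfur, the groups that could migrate are methyl and primary alkyl with low migratory aptitude, the temperature is low, and the gem-disubstitution at C3 and C5 holds the two oxygens close together.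

Step 15
Reactants: 20 bis-silylated dioxolane
Product: 21 2-[(3S,5S)-5-{2-(tert-butyldiphenylsilyloxy)ethyl}-3,5-dimethyl-1,2-dioxolan-3-yl]ethan-1-ol
Conditions: pyridinium p-toluenesulfonate (0.2 equiv), MeOH, rt
Reagents that add atoms: none
Why: Acid-catalysed methanolysis distinguishes the primary tert-butyldimethylsilyl ether from the much more acid-stable tert-butyldiphenylsilyl ether; a fully substituted dialkyl peroxide is inert to mild acid.

Step 16
Reactants: 21 dioxolane alcohol
Product: 22 2-[(3R,5S)-5-{2-(tert-butyldiphenylsilyloxy)ethyl}-3,5-dimethyl-1,2-dioxolan-3-yl]acetaldehyde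
Conditions: Dess–Martin periodinane, pyridine, CH2Cl2, 0 °C to rt
Reagents that add atoms: none
Why: Dess–Martin oxidation is neutral and free of metals and reducing by-products, so the O–O bond survives; pyridine takes up the acetic acid so that the β-peroxy aldehyde is not enolised.

Step 17
Reactants: 23 2-(4-bromobutyl)-1,3-dioxolane
Product: 24 [4-(1,3-dioxolan-2-yl)butyl]triphenylphosphonium bromide
Conditions: PPh3, MeCN, reflux
Reagents that add atoms: triphenylphosphine, c1ccc(cc1)P(c1ccccc1)c1ccccc1
Why: SN2 quaternisation of the phosphine by the primary bromide; the cyclic acetal is stable under these neutral conditions.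

Step 18
Reactants: 22 dioxolane acetaldehyde; 24 phosphonium bromide
Product: 26 tert-butyl(2-{(3S,5S)-5-[(2Z)-6-(1,3-dioxolan-2-yl)hex-2-en-1-yl]-3,5-dimethyl-1,2-dioxolan-3-yl}ethoxy)diphenylsilane, via ylide 25 (not isolated)
Conditions: 24, NaN(SiMe3)2, THF, 0 °C; then 22, −78 to 0 °C
Reagents that add atoms: none
Why: Wittig olefination with a non-stabilised ylide at low temperature, where addition to the carbonyl group is much faster than enolisation of the aldehyde. The Z geometry is of no consequence because the alkene is reduced next.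

Step 19
Reactants: 26 Z-alkene acetal
Product: 27 tert-butyl(2-{(3S,5S)-5-[6-(1,3-dioxolan-2-yl)hexyl]-3,5-dimethyl-1,2-dioxolan-3-yl}ethoxy)diphenylsilane
Conditions: 2-nitrobenzenesulfonohydrazide (5 equiv), Et3N, CH2Cl2, rt
Reagents that add atoms: none
Why: Diimide, released from the sulfonyl hydrazide, transfers two hydrogens to the alkene in a concerted, metal-free step that leaves the O–O bond, the acetal and the silyl ether alone (diimide reduction).

Step 20
Reactants: 27 saturated acetal
Product: 28 7-[(3S,5S)-5-{2-(tert-butyldiphenylsilyloxy)ethyl}-3,5-dimethyl-1,2-dioxolan-3-yl]heptanal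
Conditions: 1 M HCl, THF, rt
Reagents that add atoms: water, O
Why: Aqueous acid hydrolysis of the ethylene acetal; the dialkyl peroxide and the tert-butyldiphenylsilyl ether tolerate dilute acid.

Step 21
Reactants: 28 heptanal
Product: 29 (2E)-9-[(3S,5S)-5-{2-(tert-butyldiphenylsilyloxy)ethyl}-3,5-dimethyl-1,2-dioxolan-3-yl]non-2-enal
Conditions: Ph3P=CHCHO, toluene, 70 °C
Reagents that add atoms: (triphenylphosphoranylidene)acetaldehyde, O=CC=P(c1ccccc1)(c1ccccc1)c1ccccc1
Why: Wittig reaction with the stabilised, non-basic formyl ylide gives the E-enal; a fully substituted dialkyl peroxide is thermally stable at this temperature.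

Step 22
Reactants: 30 (3Z)-hex-3-en-1-ol
Product: 31 5-{[(3Z)-hex-3-en-1-yl]sulfanyl}-1-phenyl-1H-tetrazole
Conditions: 1-phenyl-1H-tetrazole-5-thiol, PPh3, diisopropyl azodicarboxylate, THF, 0 °C to rt
Reagents that add atoms: 1-phenyl-1H-tetrazole-5-thiol, Sc1nnnn1-c1ccccc1
Why: Mitsunobu thioetherification of the primary alcohol with the acidic tetrazole thiol; the Z-alkene is not involved.

Step 23
Reactants: 31 tetrazolyl sulfide
Product: 32 5-{[(3Z)-hex-3-en-1-yl]sulfonyl}-1-phenyl-1H-tetrazole
Conditions: (NH4)6Mo7O24·4H2O (10 mol%), 30% H2O2, EtOH, 0 °C to rt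
Reagents that add atoms: hydrogen peroxide, OO
Why: Molybdate-catalysed oxidation takes the sulfide to the sulfone; a 1,2-disubstituted alkene is not epoxidised under these conditions.

Step 24
Reactants: 29 E-enal; 32 tetrazolyl sulfone
Product: 33 tert-butyl(2-{(3S,5S)-3,5-dimethyl-5-[(7E,9E,12Z)-pentadeca-7,9,12-trien-1-yl]-1,2-dioxolan-3-yl}ethoxy)diphenylsilane
Conditions: 32, KN(SiMe3)2, DME, −60 °C; then 29, −60 °C to rt
Reagents that add atoms: none
Why: Julia–Kocienski olefination: the metalated phenyltetrazolyl sulfone adds to the enal, and Smiles rearrangement with loss of sulfur dioxide and the tetrazolone forms the C9′=C10′ bond, E-selectively with a potassium counter-ion in an ether solvent. The existing E and Z alkenes are carried in unchanged, and the sulfone is metalated before the enal is added.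

Step 25
Reactants: 33 triene silyl ether
Product: 34 2-{(3S,5S)-3,5-dimethyl-5-[(7E,9E,12Z)-pentadeca-7,9,12-trien-1-yl]-1,2-dioxolan-3-yl}ethan-1-ol
Conditions: n-Bu4NF, AcOH (1:1), THF, 0 °C to rt
Reagents that add atoms: none
Why: Fluoride cleaves the Si–O bond; buffering with acetic acid keeps the medium from isomerising the skipped triene, and dialkyl peroxides are inert to fluoride.

Step 26
Reactants: 34 triene alcohol
Product: 35 2-{(3R,5S)-3,5-dimethyl-5-[(7E,9E,12Z)-pentadeca-7,9,12-trien-1-yl]-1,2-dioxolan-3-yl}acetic acid
Conditions: TEMPO (0.2 equiv), PhI(OAc)2 (2.2 equiv), MeCN/pH 7 buffer, rt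
Reagents that add atoms: water, O
Why: Oxoammonium-mediated oxidation takes the primary alcohol through the aldehyde hydrate to the acid without a metal and without affecting the alkenes or the O–O bond. The medium stays neutral, so no enolate β to the peroxide is formed.

## Compound list

1 | (R)-mevalonolactone, (4R)-4-hydroxy-4-methyloxan-2-one | C[C@@]1(O)CCOC(=O)C1 | starting material
2 | potassium (3R)-3,5-dihydroxy-3-methylpentanoate | [K+].[O-]C(=O)C[C@](C)(O)CCO | intermediate
3 | methyl (3R)-3,5-dihydroxy-3-methylpentanoate | COC(=O)C[C@](C)(O)CCO | intermediate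
4 | methyl (3R)-3-methyl-3,5-bis(triethylsilyloxy)pentanoate | COC(=O)C[C@](C)(O[Si](CC)(CC)CC)CCO[Si](CC)(CC)CC | intermediate
5 | (3S)-3-methyl-3,5-bis(triethylsilyloxy)pentan-1-ol | OCC[C@](C)(O[Si](CC)(CC)CC)CCO[Si](CC)(CC)CC | intermediate
6 | tert-butyl{[(3R)-3-methyl-3,5-bis(triethylsilyloxy)pentyl]oxy}diphenylsilane | CC(C)(C)[Si](c1ccccc1)(c1ccccc1)OCC[C@](C)(O[Si](CC)(CC)CC)CCO[Si](CC)(CC)CC | intermediate
7 | (3S)-5-(tert-butyldiphenylsilyloxy)-3-methyl-3-(triethylsilyloxy)pentanal | O=CC[C@@](C)(O[Si](CC)(CC)CC)CCO[Si](c1ccccc1)(c1ccccc1)C(C)(C)C | intermediate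
8 | tert-butyl{[(3R)-3-methyl-3-(triethylsilyloxy)hex-5-yn-1-yl]oxy}diphenylsilane | C#CC[C@@](C)(O[Si](CC)(CC)CC)CCO[Si](c1ccccc1)(c1ccccc1)C(C)(C)C | intermediate
9 | [(1E,4R)-6-(tert-butyldiphenylsilyloxy)-2,4-dimethyl-4-(triethylsilyloxy)hex-1-en-1-yl]dimethylalane | C[Al](C)/C=C(\C)C[C@@](C)(O[Si](CC)(CC)CC)CCO[Si](c1ccccc1)(c1ccccc1)C(C)(C)C | intermediate
10 | (2E,5R)-7-(tert-butyldiphenylsilyloxy)-3,5-dimethyl-5-(triethylsilyloxy)hept-2-en-1-ol | OC/C=C(\C)C[C@@](C)(O[Si](CC)(CC)CC)CCO[Si](c1ccccc1)(c1ccccc1)C(C)(C)C | intermediate
11 | [(2S,3S)-3-{(2S)-4-(tert-butyldiphenylsilyloxy)-2-methyl-2-(triethylsilyloxy)butyl}-3-methyloxiran-2-yl]methanol | OC[C@@H]1O[C@@]1(C)C[C@@](C)(O[Si](CC)(CC)CC)CCO[Si](c2ccccc2)(c2ccccc2)C(C)(C)C | intermediate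
12 | (3R,5S)-7-(tert-butyldiphenylsilyloxy)-3,5-dimethyl-5-(triethylsilyloxy)heptane-1,3-diol | OCC[C@@](C)(O)C[C@@](C)(O[Si](CC)(CC)CC)CCO[Si](c1ccccc1)(c1ccccc1)C(C)(C)C | intermediate
13 | (3R,5S)-7-(tert-butyldiphenylsilyloxy)-3-hydroxy-3,5-dimethyl-5-(triethylsilyloxy)heptyl 4-methylbenzenesulfonate | Cc1ccc(cc1)S(=O)(=O)OCC[C@@](C)(O)C[C@@](C)(O[Si](CC)(CC)CC)CCO[Si](c2ccccc2)(c2ccccc2)C(C)(C)C | intermediate
14 | tert-butyl{(3S)-3-methyl-4-[(2R)-2-methyloxetan-2-yl]-3-(triethylsilyloxy)butoxy}diphenylsilane | C[C@@]1(CCO1)C[C@@](C)(O[Si](CC)(CC)CC)CCO[Si](c2ccccc2)(c2ccccc2)C(C)(C)C | intermediate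
15 | (3S,5S)-7-(tert-butyldiphenylsilyloxy)-3-hydroperoxy-3,5-dimethyl-5-(triethylsilyloxy)heptan-1-ol | OCC[C@](C)(OO)C[C@@](C)(O[Si](CC)(CC)CC)CCO[Si](c1ccccc1)(c1ccccc1)C(C)(C)C | intermediate
16 | (3S,5S)-7-(tert-butyldiphenylsilyloxy)-3-hydroperoxy-3,5-dimethylheptane-1,5-diol | OCC[C@](C)(OO)C[C@@](C)(O)CCO[Si](c1ccccc1)(c1ccccc1)C(C)(C)C | intermediate
17 | (3S,5S)-7-(tert-butyldimethylsilyloxy)-5-[(tert-butyldimethylsilyl)peroxy]-1-(tert-butyldiphenylsilyloxy)-3,5-dimethylheptan-3-ol | CC(C)(C)[Si](C)(C)OCC[C@](C)(OO[Si](C)(C)C(C)(C)C)C[C@@](C)(O)CCO[Si](c1ccccc1)(c1ccccc1)C(C)(C)C | intermediate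
18 | (3S,5S)-7-(tert-butyldimethylsilyloxy)-1-(tert-butyldiphenylsilyloxy)-5-hydroperoxy-3,5-dimethylheptan-3-ol | CC(C)(C)[Si](C)(C)OCC[C@](C)(OO)C[C@@](C)(O)CCO[Si](c1ccccc1)(c1ccccc1)C(C)(C)C | intermediate
19 | (3S,5S)-7-(tert-butyldimethylsilyloxy)-1-(tert-butyldiphenylsilyloxy)-3,5-dimethyl-5-{[(2,4,6-triisopropylphenyl)sulfonyl]peroxy}heptan-3-ol | CC(C)(C)[Si](C)(C)OCC[C@](C)(OOS(=O)(=O)c1c(cc(cc1C(C)C)C(C)C)C(C)C)C[C@@](C)(O)CCO[Si](c2ccccc2)(c2ccccc2)C(C)(C)C | intermediate
20 | tert-butyl(2-{(3S,5S)-5-[2-(tert-butyldiphenylsilyloxy)ethyl]-3,5-dimethyl-1,2-dioxolan-3-yl}ethoxy)dimethylsilane | CC(C)(C)[Si](C)(C)OCC[C@@]1(C)C[C@](C)(CCO[Si](c2ccccc2)(c2ccccc2)C(C)(C)C)OO1 | intermediate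
21 | 2-[(3S,5S)-5-{2-(tert-butyldiphenylsilyloxy)ethyl}-3,5-dimethyl-1,2-dioxolan-3-yl]ethan-1-ol | OCC[C@@]1(C)C[C@](C)(CCO[Si](c2ccccc2)(c2ccccc2)C(C)(C)C)OO1 | intermediate
22 | 2-[(3R,5S)-5-{2-(tert-butyldiphenylsilyloxy)ethyl}-3,5-dimethyl-1,2-dioxolan-3-yl]acetaldehyde | O=CC[C@@]1(C)C[C@](C)(CCO[Si](c2ccccc2)(c2ccccc2)C(C)(C)C)OO1 | intermediate
23 | 2-(4-bromobutyl)-1,3-dioxolane | BrCCCCC1OCCO1 | starting material
24 | [4-(1,3-dioxolan-2-yl)butyl]triphenylphosphonium bromide | [Br-].C(CCCC1OCCO1)[P+](c2ccccc2)(c2ccccc2)c2ccccc2 | intermediate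
25 | [4-(1,3-dioxolan-2-yl)butylidene]triphenylphosphorane | C(CCCC1OCCO1)=P(c2ccccc2)(c2ccccc2)c2ccccc2 | intermediate
26 | tert-butyl(2-{(3S,5S)-5-[(2Z)-6-(1,3-dioxolan-2-yl)hex-2-en-1-yl]-3,5-dimethyl-1,2-dioxolan-3-yl}ethoxy)diphenylsilane | O1CCOC1CCC/C=C\C[C@@]2(C)C[C@](C)(CCO[Si](c3ccccc3)(c3ccccc3)C(C)(C)C)OO2 | intermediate
27 | tert-butyl(2-{(3S,5S)-5-[6-(1,3-dioxolan-2-yl)hexyl]-3,5-dimethyl-1,2-dioxolan-3-yl}ethoxy)diphenylsilane | O1CCOC1CCCCCC[C@@]2(C)C[C@](C)(CCO[Si](c3ccccc3)(c3ccccc3)C(C)(C)C)OO2 | intermediate
28 | 7-[(3S,5S)-5-{2-(tert-butyldiphenylsilyloxy)ethyl}-3,5-dimethyl-1,2-dioxolan-3-yl]heptanal | O=CCCCCCC[C@@]1(C)C[C@](C)(CCO[Si](c2ccccc2)(c2ccccc2)C(C)(C)C)OO1 | intermediate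
29 | (2E)-9-[(3S,5S)-5-{2-(tert-butyldiphenylsilyloxy)ethyl}-3,5-dimethyl-1,2-dioxolan-3-yl]non-2-enal | O=C/C=C/CCCCCC[C@@]1(C)C[C@](C)(CCO[Si](c2ccccc2)(c2ccccc2)C(C)(C)C)OO1 | intermediate
30 | (3Z)-hex-3-en-1-ol | CC/C=C\CCO | starting material
31 | 5-{[(3Z)-hex-3-en-1-yl]sulfanyl}-1-phenyl-1H-tetrazole | CC/C=C\CCSc1nnnn1-c1ccccc1 | intermediate
32 | 5-{[(3Z)-hex-3-en-1-yl]sulfonyl}-1-phenyl-1H-tetrazole | CC/C=C\CCS(=O)(=O)c1nnnn1-c1ccccc1 | intermediate
33 | tert-butyl(2-{(3S,5S)-3,5-dimethyl-5-[(7E,9E,12Z)-pentadeca-7,9,12-trien-1-yl]-1,2-dioxolan-3-yl}ethoxy)diphenylsilane | CC/C=C\C/C=C/C=C/CCCCCC[C@@]1(C)C[C@](C)(CCO[Si](c2ccccc2)(c2ccccc2)C(C)(C)C)OO1 | intermediate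
34 | 2-{(3S,5S)-3,5-dimethyl-5-[(7E,9E,12Z)-pentadeca-7,9,12-trien-1-yl]-1,2-dioxolan-3-yl}ethan-1-ol | CC/C=C\C/C=C/C=C/CCCCCC[C@@]1(C)C[C@](C)(CCO)OO1 | intermediate
35 | 2-{(3R,5S)-3,5-dimethyl-5-[(7E,9E,12Z)-pentadeca-7,9,12-trien-1-yl]-1,2-dioxolan-3-yl}acetic acid | CC/C=C\C/C=C/C=C/CCCCCC[C@@]1(C)C[C@](C)(CC(=O)O)OO1 | target

## Step count and least certain steps

Total step count: 26. Longest linear sequence: 23 steps (steps 1 to 16, 18 to 21 and 24 to 26); steps 17, 22 and 23 make the two side-chain reagents.

**Step 14 (key step).** The most likely failure is that peroxysulfonate 19 loses sulfonate with 1,2-shift of a C5 substituent to oxygen before the C3 alkoxide can attack, or that the alkoxide takes the sulfonyl group instead. Tertiary peroxysulfonates are inherently set up for this rearrangement.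

The fallback uses known chemistry; it sets out from 18 and comes back at 20. The tertiary C3 carbinol of 18 is ionised with BF3·OEt2 in CH2Cl2 at low temperature and the C5 hydroperoxide captures the cation. This is the intramolecular form of the acid-catalysed condensation of tertiary alcohols with hydroperoxides, by which tetraalkyl-1,2-dioxolanes are made from 1,3-diols. The C3–O bond is then formed at a planar cation, so control at C3 is given up. Compound 20 would form together with its C3 epimer, tert-butyl(2-{(3S,5R)-5-[2-(tert-butyldiphenylsilyloxy)ethyl]-3,5-dimethyl-1,2-dioxolan-3-yl}ethoxy)dimethylsilane F1, and the two would be separated by chromatography.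

**Step 11.** The activated oxetane may ionise fully to a tertiary cation. That would erode the inversion at C5, open the way to elimination, or let the product hydroperoxide attack a second oxetane.

The fallback sets out from 10 and comes back at 16, replacing the ionic opening by a radical peroxidation. The allylic hydroxyl of 10 is silylated (Et3SiCl, imidazole) to tert-butyl{[(3R,5E)-3,5-dimethyl-3,7-bis(triethylsilyloxy)hept-5-en-1-yl]oxy}diphenylsilane F2. Isayama–Mukaiyama hydroperoxysilylation (Co(acac)2 cat., O2, Et3SiH) then places a silylperoxy group on the more substituted alkene carbon through a tertiary radical. This gives (3S,5RS)-1-(tert-butyldiphenylsilyloxy)-3,5-dimethyl-3,7-bis(triethylsilyloxy)-5-(triethylsilylperoxy)heptane F3 as both C5 epimers. Acid methanolysis under the conditions of step 12 strips the three triethylsilyl groups and gives 16 together with its C5 epimer, (3R,5S)-7-(tert-butyldiphenylsilyloxy)-3-hydroperoxy-3,5-dimethylheptane-1,5-diol F4, which is removed by chromatography. Steps 8 to 12 are bypassed at the price of stereocontrol at C5.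

**Step 18.** The basic ylide may deprotonate aldehyde 22 next to the carbonyl group. The enolate would then expel the peroxide oxygen on C5 and open the ring.

The fallback sets out from 21 and comes back at 28, and never places a carbonyl group β to the peroxide. Alcohol 21 is converted (I2, PPh3, imidazole) into tert-butyl{2-[(3S,5R)-5-(2-iodoethyl)-3,5-dimethyl-1,2-dioxolan-3-yl]ethoxy}diphenylsilane F5. The iodide is displaced at carbon by the dilithium alkoxide-acetylide of pent-4-yn-1-ol (n-BuLi, THF/DMPU) to give 7-[(3S,5S)-5-{2-(tert-butyldiphenylsilyloxy)ethyl}-3,5-dimethyl-1,2-dioxolan-3-yl]hept-4-yn-1-ol F6. Exhaustive diimide reduction of the triple bond gives 7-[(3S,5S)-5-{2-(tert-butyldiphenylsilyloxy)ethyl}-3,5-dimethyl-1,2-dioxolan-3-yl]heptan-1-ol F7. Dess–Martin oxidation then gives 28.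

**Step 24.** The new C9′=C10′ bond may form with poor E-selectivity, because enals are less selective partners than saturated aldehydes. The potassium base may also move the skipped double bonds into conjugation.

The fallback sets out from 29 and, for the reagent, from 30; it comes back at 33. It sets the geometry by equilibration instead of by the olefination. Alcohol 30 is converted (I2, PPh3, imidazole) into (3Z)-1-iodohex-3-ene F8 and then (PPh3, MeCN, reflux) into [(3Z)-hex-3-en-1-yl]triphenylphosphonium iodide F9. Its non-stabilised ylide (NaN(SiMe3)2, THF, −78 °C) reacts with 29 to give the 9′Z isomer, tert-butyl(2-{(3S,5S)-3,5-dimethyl-5-[(7E,9Z,12Z)-pentadeca-7,9,12-trien-1-yl]-1,2-dioxolan-3-yl}ethoxy)diphenylsilane F10. A catalytic amount of iodine in daylight then isomerises the conjugated diene to the more stable E,E form without moving the isolated Z-alkene, which gives 33.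

## Further compounds

F1 | step 14 | tert-butyl(2-{(3S,5R)-5-[2-(tert-butyldiphenylsilyloxy)ethyl]-3,5-dimethyl-1,2-dioxolan-3-yl}ethoxy)dimethylsilane | CC(C)(C)[Si](C)(C)OCC[C@@]1(C)C[C@@](C)(CCO[Si](c2ccccc2)(c2ccccc2)C(C)(C)C)OO1
F2 | step 11 | tert-butyl{[(3R,5E)-3,5-dimethyl-3,7-bis(triethylsilyloxy)hept-5-en-1-yl]oxy}diphenylsilane | CC[Si](CC)(CC)OC/C=C(\C)C[C@@](C)(O[Si](CC)(CC)CC)CCO[Si](c1ccccc1)(c1ccccc1)C(C)(C)C
F3 | step 11 | (3S,5RS)-1-(tert-butyldiphenylsilyloxy)-3,5-dimethyl-3,7-bis(triethylsilyloxy)-5-(triethylsilylperoxy)heptane, both C5 epimers | CC[Si](CC)(CC)OCCC(C)(OO[Si](CC)(CC)CC)C[C@@](C)(O[Si](CC)(CC)CC)CCO[Si](c1ccccc1)(c1ccccc1)C(C)(C)C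
F4 | step 11 | (3R,5S)-7-(tert-butyldiphenylsilyloxy)-3-hydroperoxy-3,5-dimethylheptane-1,5-diol | OCC[C@@](C)(OO)C[C@@](C)(O)CCO[Si](c1ccccc1)(c1ccccc1)C(C)(C)C
F5 | step 18 | tert-butyl{2-[(3S,5R)-5-(2-iodoethyl)-3,5-dimethyl-1,2-dioxolan-3-yl]ethoxy}diphenylsilane | ICC[C@@]1(C)C[C@](C)(CCO[Si](c2ccccc2)(c2ccccc2)C(C)(C)C)OO1
F6 | step 18 | 7-[(3S,5S)-5-{2-(tert-butyldiphenylsilyloxy)ethyl}-3,5-dimethyl-1,2-dioxolan-3-yl]hept-4-yn-1-ol | OCCCC#CCC[C@@]1(C)C[C@](C)(CCO[Si](c2ccccc2)(c2ccccc2)C(C)(C)C)OO1
F7 | step 18 | 7-[(3S,5S)-5-{2-(tert-butyldiphenylsilyloxy)ethyl}-3,5-dimethyl-1,2-dioxolan-3-yl]heptan-1-ol | OCCCCCCC[C@@]1(C)C[C@](C)(CCO[Si](c2ccccc2)(c2ccccc2)C(C)(C)C)OO1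
F8 | step 24 | (3Z)-1-iodohex-3-ene | CC/C=C\CCI
F9 | step 24 | [(3Z)-hex-3-en-1-yl]triphenylphosphonium iodide | CC/C=C\CC[P+](c1ccccc1)(c1ccccc1)c1ccccc1.[I-]
F10 | step 24 | tert-butyl(2-{(3S,5S)-3,5-dimethyl-5-[(7E,9Z,12Z)-pentadeca-7,9,12-trien-1-yl]-1,2-dioxolan-3-yl}ethoxy)diphenylsilane | CC/C=C\C/C=C\C=C\CCCCCC[C@@]1(C)C[C@](C)(CCO[Si](c2ccccc2)(c2ccccc2)C(C)(C)C)OO1
A1 | alternative 1 | dimethyl 2,2'-[(3R,5R)-3,5-dimethyl-1,2-dioxolane-3,5-diyl]diacetate, formed as the racemate | COC(=O)C[C@@]1(C)C[C@](C)(CC(=O)OC)OO1
A2 | alternative 1 | 3,5-dimethoxy-3,5-dimethyl-1,2-dioxolane, mixture of stereoisomers | COC1(C)CC(C)(OC)OO1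
A3 | alternative 2 | 2,2'-[(3S,5S)-3,5-dimethyl-1,2-dioxolane-3,5-diyl]di(ethan-1-ol) | OCC[C@@]1(C)C[C@](C)(CCO)OO1
A4 | alternative 2 | (2R,2'R)-2,2'-methylenebis(2-methyloxetane) | C[C@@]1(CCO1)C[C@@]1(C)CCO1
A5 | alternative 3 | 2-[(3S,5R)-5-{(1S)-7-(tert-butyldiphenylsilyloxy)-1-iodoheptyl}-3,5-dimethyl-1,2-dioxolan-3-yl]ethan-1-ol | CC(C)(C)[Si](c1ccccc1)(c1ccccc1)OCCCCCC[C@H](I)[C@@]1(C)C[C@](C)(CCO)OO1
A6 | alternative 3 | (3R,5E)-12-(tert-butyldiphenylsilyloxy)-3-hydroperoxy-3,5-dimethyldodec-5-en-1-ol | CC(C)(C)[Si](c1ccccc1)(c1ccccc1)OCCCCCC/C=C(\C)C[C@@](C)(OO)CCO
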